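**Retrosynthetic overview**
1. The strategy rests on ring A. Starting from the C4a=C8a edge it shares with ring C, ring A carries C5–OH (peri to the C4 ketone), C6–prenyl, C7–OMe and C8–H. A vinylketene and a 1-alkoxyalkyne write exactly this order onto an alkene. Ring A is therefore made last by cutting C5–C6, C7–C8 and C4a–C5 (and C8–C8a through the Wolff shift), which leads to diazoketone 10 and ynol ether 14.
2. Diazoketone 10 comes from acid 8 through the acid chloride and about one equivalent of CH2N2. Acid 8 is released from a tert-butyl ester with acid, because ring C bearing an acyl group on C8a does not tolerate base.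
3. Ring C is closed by O1–C8a cyclodehydration of 2,4-diketoester 6, made by Claisen condensation of silylated aldol 4 with di-tert-butyl oxalate. C2 (S) is set in step 1 by a catalytic asymmetric acetone aldol on aldehyde 1, which brings ring B.
4. Ynol ether 14 is made in one flask from chloroacetaldehyde dimethyl acetal and prenyl bromide.
5. Order of rings: B (bought), C (step 4), A (step 7).

Key step: step 7

Remark: flavanone numbering (O1, C2–C4, C4a, C5–C8, C8a) is used for ring A and ring C atoms in all intermediates (pyranone C6 = C8a, pyranone C5 = C4a), C2 of the target SMILES reads as S, and the aldol catalyst (from Boc-D-proline and (R)-2-amino-4-methyl-1,1-diphenylpentan-1-ol) is not counted as a step.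

**Step 1**
Reactants: 1 3,4,5-trimethoxybenzaldehyde; 2 acetone
Product: 3 (S)-4-hydroxy-4-(3,4,5-trimethoxyphenyl)butan-2-one
Conditions: (R)-N-[(R)-1-hydroxy-4-methyl-1,1-diphenylpentan-2-yl]pyrrolidine-2-carboxamide (10 mol %), acetone (solvent), −40 °C
Reagents that add atoms: none
Why: Enamine-catalysed direct asymmetric aldol addition, in which the acetone enamine of the D-proline amide attacks the Si face of the aldehyde held by hydrogen bonds to the amide N–H and the carbinol O–H, so that C2 is set as S, the mirror image of the R sense of the L-proline series.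

**Step 2**
Reactants: 3 (S)-4-hydroxy-4-(3,4,5-trimethoxyphenyl)butan-2-one
Product: 4 (S)-4-(triethylsilyloxy)-4-(3,4,5-trimethoxyphenyl)butan-2-one
Conditions: Et3SiCl (1.2 equiv), imidazole (2 equiv), CH2Cl2, 0 °C → rt
Reagents that add atoms: chlorotriethylsilane, CC[Si](Cl)(CC)CC
Why: Routine silylation of a secondary benzylic alcohol, which keeps an alkoxide (retro-aldol, O-acylation) out of the Claisen step and does not touch the stereocentre.

**Step 3**
Reactants: 4 (S)-4-(triethylsilyloxy)-4-(3,4,5-trimethoxyphenyl)butan-2-one; 5 di-tert-butyl oxalate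
Product: 6 tert-butyl (S)-2,4-dioxo-6-(triethylsilyloxy)-6-(3,4,5-trimethoxyphenyl)hexanoate (mainly enolised)
Conditions: LiN(SiMe3)2 (2.2 equiv), THF, −78 °C; 5 (1.3 equiv), −78 → −40 °C; AcOH (2.2 equiv), −78 °C
Reagents that add atoms: none
Why: Crossed Claisen condensation in which kinetic deprotonation of the methyl group avoids the internal enolate that would expel silanolate, the non-enolisable oxalate can only be the acceptor, and the second equivalent of base stores the acidic diketoester as its enolate.

**Step 4**
Reactants: 6 tert-butyl (S)-2,4-dioxo-6-(triethylsilyloxy)-6-(3,4,5-trimethoxyphenyl)hexanoate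
Product: 8 (S)-4-oxo-2-(3,4,5-trimethoxyphenyl)-3,4-dihydro-2H-pyran-6-carboxylic acid, via tert-butyl pyranonecarboxylate 7 (not isolated)
Conditions: CF3CO2H/CH2Cl2 (1:3), 0 °C → rt; evaporation, crystallisation (no basic extraction)
Reagents that add atoms: none
Why: Acid-mediated desilylation, cyclodehydration of O1 onto the α-keto ester carbon (closing ring C) and E1 loss of isobutene run in one flask without breaking the C2–O bond, whereas hydroxide would open this pyranone by E1cB expulsion of the stabilised diketoester enolate and racemise C2.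

**Step 5**
Reactants: 8 (S)-4-oxo-2-(3,4,5-trimethoxyphenyl)-3,4-dihydro-2H-pyran-6-carboxylic acid
Product: 10 (S)-6-(2-diazoacetyl)-2-(3,4,5-trimethoxyphenyl)-2,3-dihydro-4H-pyran-4-one, via acid chloride 9 (not isolated)
Conditions: Me2C=C(Cl)NMe2 (1.1 equiv), CH2Cl2, 0 °C; then added to CH2N2 (1.1 equiv), CaO (1.1 equiv), Et2O, 0 °C
Reagents that add atoms: diazomethane, C=[N+]=[N-]
Why: Neutral acid chloride formation with the α-chloroenamine followed by Arndt–Eistert-type acylation of diazomethane, run with about one equivalent of CH2N2 and CaO as HCl scavenger so that no excess dipole remains to add to the C4a=C8a bond, which is itself only a mediocre dipolarophile because it is trisubstituted and carries the O1 donor.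

**Step 6**
Reactants: 11 chloroacetaldehyde dimethyl acetal; 12 1-bromo-3-methylbut-2-ene (prenyl bromide)
Product: 14 1-methoxy-5-methylhex-4-en-1-yne, via sodium methoxyacetylide 13 (not isolated)
Conditions: NaNH2 (3.0 equiv), NH3(l), −33 °C; then 12 (0.95 equiv), −78 → −33 °C; distillation from K2CO3 under reduced pressure
Reagents that add atoms: none
Why: Two base-induced eliminations (HCl, MeOH) and a deprotonation give the acetylide, which is alkylated by SN2 at the primary carbon of prenyl bromide, and the methyl ether has no β-hydrogen, so the ynol ether cannot fragment by a retro-ene reaction in the later heating.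

**Step 7**
Reactants: 10 (S)-6-(2-diazoacetyl)-2-(3,4,5-trimethoxyphenyl)-2,3-dihydro-4H-pyran-4-one; 14 1-methoxy-5-methylhex-4-en-1-yne
Product: 19 artoflavanone [(2S)-5-hydroxy-7-methoxy-6-(3-methylbut-2-enyl)-2-(3,4,5-trimethoxyphenyl)chroman-4-one], via vinylketene 15 (not isolated), via alkenylcyclobutenone 16 (not isolated), via dienylketene 17 (not isolated), via cyclohexadienone tautomer 18 (not isolated)
Conditions: 14 (2 equiv), ClCH2CH2Cl (0.05 M, dry, degassed), 405 nm LED, 20 °C, until 10 is consumed; then reflux (83 °C) in the dark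
Reagents that add atoms: none
Why: Light absorbed in the long-wavelength band of 10 expels N2 and C8a shifts from the acyl carbon to the former diazo carbon (Wolff rearrangement, new bond C8–C8a), giving vinylketene 15 whose ketene carbon is the future C5 and whose CH is the future C8. The nucleophilic prenyl-bearing carbon of 14 attacks C5 and the methoxy-bearing carbon closes on C8 ([2+2] cycloaddition, bonds C5–C6 and C7–C8) to give cyclobutenone 16, whose reversible conrotatory 4π opening on heating cleaves C5–C8 and gives dienylketene 17. Ring A then closes by a disrotatory 6π electrocyclisation that joins C5 to C4a, and dienone 18 enolises to the phenol chelated to the C4 ketone; the whole is the diazoketone variant of the Danheiser benzannulation, established for alkenyl and heteroaryl diazoketones with alkoxy- and siloxyalkynes. No lasting stereocentre is created (the sp3 carbons C8 of 16 and C4a of 18 are erased on the way), and C2 should stay S because no acid or base is present, because 405 nm light is not absorbed by the pyranone, cyclobutenone or aryl chromophores left after loss of N2, and because the photolabile flavanone appears only in the dark stage. The order O5, prenyl, OMe, H is fixed by the polarisation of the ynol ether, and the alkyne wins over the prenyl alkene of 14 because it is by far the better nucleophile toward a ketene. Ring C holds the ketenyl group cis to C4a–H and trans to C4, so closure onto the C4 carbonyl oxygen is geometrically excluded, and only the isomer of 17 with C6 and C8a cis can cyclise while the other returns through 16.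

**Compound list**
1 | 3,4,5-trimethoxybenzaldehyde | COc1cc(C=O)cc(OC)c1OC | starting material
2 | acetone | CC(C)=O | starting material
3 | (S)-4-hydroxy-4-(3,4,5-trimethoxyphenyl)butan-2-one | CC(=O)C[C@@H](c1cc(OC)c(OC)c(OC)c1)O | intermediate
4 | (S)-4-(triethylsilyloxy)-4-(3,4,5-trimethoxyphenyl)butan-2-one | CC(=O)C[C@@H](c1cc(OC)c(OC)c(OC)c1)O[Si](CC)(CC)CC | intermediate
5 | di-tert-butyl oxalate | CC(C)(C)OC(=O)C(=O)OC(C)(C)C | starting material
6 | tert-butyl (S)-2,4-dioxo-6-(triethylsilyloxy)-6-(3,4,5-trimethoxyphenyl)hexanoate | CC(C)(C)OC(=O)C(=O)CC(=O)C[C@@H](c1cc(OC)c(OC)c(OC)c1)O[Si](CC)(CC)CC | intermediate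
7 | tert-butyl (S)-4-oxo-2-(3,4,5-trimethoxyphenyl)-3,4-dihydro-2H-pyran-6-carboxylate | CC(C)(C)OC(=O)C1=CC(=O)C[C@@H](c2cc(OC)c(OC)c(OC)c2)O1 | intermediate
8 | (S)-4-oxo-2-(3,4,5-trimethoxyphenyl)-3,4-dihydro-2H-pyran-6-carboxylic acid | OC(=O)C1=CC(=O)C[C@@H](c2cc(OC)c(OC)c(OC)c2)O1 | intermediate
9 | (S)-4-oxo-2-(3,4,5-trimethoxyphenyl)-3,4-dihydro-2H-pyran-6-carbonyl chloride | ClC(=O)C1=CC(=O)C[C@@H](c2cc(OC)c(OC)c(OC)c2)O1 | intermediate
10 | (S)-6-(2-diazoacetyl)-2-(3,4,5-trimethoxyphenyl)-2,3-dihydro-4H-pyran-4-one | [N-]=[N+]=CC(=O)C1=CC(=O)C[C@@H](c2cc(OC)c(OC)c(OC)c2)O1 | intermediate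
11 | chloroacetaldehyde dimethyl acetal | COC(CCl)OC | starting material
12 | 1-bromo-3-methylbut-2-ene (prenyl bromide) | CC(C)=CCBr | starting material
13 | sodium methoxyacetylide | [Na+].[C-]#COC | intermediate
14 | 1-methoxy-5-methylhex-4-en-1-yne | COC#CCC=C(C)C | intermediate
15 | (S)-6-(2-oxoethenyl)-2-(3,4,5-trimethoxyphenyl)-2,3-dihydro-4H-pyran-4-one (vinylketene) | O=C=CC1=CC(=O)C[C@@H](c2cc(OC)c(OC)c(OC)c2)O1 | intermediate
16 | 3-methoxy-2-(3-methylbut-2-enyl)-4-[(S)-4-oxo-2-(3,4,5-trimethoxyphenyl)-3,4-dihydro-2H-pyran-6-yl]cyclobut-2-en-1-one (both epimers at the ring sp3 carbon) | O=C1C(CC=C(C)C)=C(OC)C1C2=CC(=O)C[C@@H](c3cc(OC)c(OC)c(OC)c3)O2 | intermediate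
17 | 3-methoxy-2-(3-methylbut-2-enyl)-4-[(S)-4-oxo-2-(3,4,5-trimethoxyphenyl)-3,4-dihydro-2H-pyran-6-yl]buta-1,3-dien-1-one (C6 and C8a cis on C7=C8) | O=C=C(CC=C(C)C)/C(OC)=C\C1=CC(=O)C[C@@H](c2cc(OC)c(OC)c(OC)c2)O1 | intermediate
18 | (2S)-7-methoxy-6-(3-methylbut-2-enyl)-2-(3,4,5-trimethoxyphenyl)-2,3-dihydro-4aH-chromene-4,5-dione (C4a undefined, transient) | COC1=C(CC=C(C)C)C(=O)C2C(=O)C[C@@H](c3cc(OC)c(OC)c(OC)c3)OC2=C1 | intermediate
19 | artoflavanone, (2S)-5-hydroxy-7-methoxy-6-(3-methylbut-2-enyl)-2-(3,4,5-trimethoxyphenyl)chroman-4-one | COc1cc2c(c(O)c1CC=C(C)C)C(=O)C[C@@H](c1cc(OC)c(OC)c(OC)c1)O2 | target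

**Step count**
Total steps: 7. Longest linear sequence: 6 (steps 1, 2, 3, 4, 5, 7).

**Steps most likely to fail**

1. Step 7.
   - Risk: the electron-poor vinylketene may be consumed by dimerisation or by traces of water faster than the methoxyalkyne adds. The small ynol ether may also be used up by hydration or oligomerisation during irradiation and heating.
   - Fallback (sets out from 12 and 10, returns at 19): the two-carbon partner and the end game are changed, so that O7 enters as a silyl ether and its methyl group is put on last.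
   - Prenyl bromide 12 is coupled with HC≡CMgBr (CuCl cat., THF) to give 5-methylhex-4-en-1-yne F1.
   - This is converted in one flask (n-BuLi; LiOOt-Bu; i-Pr3SiOTf; THF, −78 → 0 °C) into the sturdier triisopropylsilyl ynol ether F2, which belongs to the alkyne class best documented for the diazoketone benzannulation.
   - Irradiation and heating of 10 with F2 as in step 7 should give the 7-O-triisopropylsilyl flavanone F3.
   - Et3N·3HF (THF, rt) frees the 5,7-dihydroxy-6-prenylflavanone F4 without base.
   - One equivalent of ethereal CH2N2 at 0 °C methylates only the acidic O7–H, because O5–H is locked in the chelate with the C4 ketone. This gives 19.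

2. Step 5.
   - Risk: dipolar cycloaddition of diazomethane to the C4a=C8a bond may compete with acylation, and slow uptake of HCl may lead to protonation and loss of the diazo group.
   - Fallback (sets out from 9, returns at 10): a diazomethane-free route.
   - Acid chloride 9 undergoes the Nef isocyanide reaction with (N-isocyanoimino)triphenylphosphorane (CH2Cl2, rt) to give the phosphazine-protected ketohydrazonoyl chloride F5.
   - Water cleaves the P=N bond to give the free ketohydrazonoyl chloride F6.
   - 1,3-Dehydrochlorination with i-Pr2NH/ZnBr2 (CH2Cl2, 0 °C, short contact) gives 10.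

3. Step 1.
   - Risk: the enamine aldol may be slow with this only moderately electrophilic aldehyde. Reversibility or dehydration during a long reaction time may erode conversion and enantiomeric purity.
   - Fallback (sets out from 1, returns at 3): the stereocentre is set by carbonyl allylation instead of an aldol.
   - Keck allylation of 1 (allylSnBu3, (S)-BINOL and Ti(OiPr)4, 10 mol % each, 4 Å sieves, CH2Cl2, −20 °C) should give (S)-1-(3,4,5-trimethoxyphenyl)but-3-en-1-ol F7 by Si-face attack.
   - Tsuji–Wacker oxidation (PdCl2 10 mol %, CuCl 1 equiv, O2, DMF/H2O, rt) converts the terminal alkene into the methyl ketone 3.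

**Further compounds**
F1 | step 7 | 5-methylhex-4-en-1-yne | C#CCC=C(C)C
F2 | step 7 | triisopropyl[(5-methylhex-4-en-1-yn-1-yl)oxy]silane | CC(C)=CCC#CO[Si](C(C)C)(C(C)C)C(C)C
F3 | step 7 | (2S)-5-hydroxy-6-(3-methylbut-2-enyl)-7-(triisopropylsilyloxy)-2-(3,4,5-trimethoxyphenyl)chroman-4-one | CC(C)=CCc1c(O[Si](C(C)C)(C(C)C)C(C)C)cc2c(c1O)C(=O)C[C@@H](c1cc(OC)c(OC)c(OC)c1)O2
F4 | step 7 | (2S)-5,7-dihydroxy-6-(3-methylbut-2-enyl)-2-(3,4,5-trimethoxyphenyl)chroman-4-one | CC(C)=CCc1c(O)cc2c(c1O)C(=O)C[C@@H](c1cc(OC)c(OC)c(OC)c1)O2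
F5 | step 5 | 2-oxo-2-[(S)-4-oxo-2-(3,4,5-trimethoxyphenyl)-3,4-dihydro-2H-pyran-6-yl]-N-(triphenylphosphoranylideneamino)ethanimidoyl chloride | O=C(C(Cl)=NN=P(c1ccccc1)(c1ccccc1)c1ccccc1)C1=CC(=O)C[C@@H](c2cc(OC)c(OC)c(OC)c2)O1
F6 | step 5 | 2-oxo-2-[(S)-4-oxo-2-(3,4,5-trimethoxyphenyl)-3,4-dihydro-2H-pyran-6-yl]ethanehydrazonoyl chloride | NN=C(Cl)C(=O)C1=CC(=O)C[C@@H](c2cc(OC)c(OC)c(OC)c2)O1
F7 | step 1 | (S)-1-(3,4,5-trimethoxyphenyl)but-3-en-1-ol | C=CC[C@@H](c1cc(OC)c(OC)c(OC)c1)O
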